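The numbers in the tables were computed for substances that don't exist; the scatter is artificial.

You want to know how far the ratio r, isomer of the product A over target, has moved by 15 d, long after the last reading.

- birch: substrate 0.20 M; run made earlier
- flask: substrate 0.10 M; time 15 d

birch run (percent of the substrate charged)

| time / d | isomer of the product A / % | target / % |
|---|---|---|
| 0.250 | 1.7 | 18.7 |
| 0.625 | 2.7 | 40.5 |
| 1.25 | 5.0 | 52.5 |
| 2.08 | 4.7 | 55.5 |
| 2.50 | 5.5 | 55.5 |
| 4.00 | 6.5 | 55.8 |
| 5.00 | 7.0 | 54.7 |

(scatter of a reading: 0.5 percentage points)

* ratio of isomer of the product A to target at 1.0 h
* ratio of isomer of the product A to target at 20 h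
* ratio of isomer of the product A to target at 15 d



I carry the percentages of the birch run over to the flask, with its 0.10 M against 0.20 M; this is an assumption, since one run cannot test it. At 20 h the neighbouring readings give r of 0.0667 and 0.0952, and 1.0 h lies before the first reading, which gives 0.0909.

For 15 d, a bound from below: if the isomer stopped rising at the last reading, r stays at 0.128. A bound from above: if its last rise, 0.5 percentage points in 1.00 d, ran on straight with target held, r reaches 0.219.

To tighten this, take the rise before it, 1 point in 1.50 d. Read as a fading rate, these give a half-life τ of the rise of 3.01 d. Now count turnovers: n, the number of τ between the last reading and 15 d, is 3.32. On this reading the isomer would near a ceiling of 9.17 %, and with target held I commit to r of 0.164. Each rise carries a scatter of 0.71 points, so the fade is a hint and the wider bounds stand.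

The forecast, reading the drift as “slow target→isomer conversion”, gave 0.08, 0.085 and 0.25, the last higher than my upper bound. The flask gives 0.0466, 0.0757 and 0.162, the last higher than my lower bound and lower than my upper one.

    target ⇌ isomer of the product B (K = 0.610, k = 0.220 h⁻¹)
    intermediate ⇌ isomer of the product A (K = 2.40, k = 0.0160 h⁻¹)
    substrate → intermediate (k = 0.0920 h⁻¹)
    intermediate ⇌ target (K = 14.0, k = 0.370 h⁻¹)

The half-life of the isomer for going back by the step that forms it, 4.3 d, is shorter than the 15 d of the flask, so 3.49 of them pass, and the flask holds 8.80 % of the isomer at 15.0 d against 9.25 % at 150 d. My count n of 3.32 has no concentration in it, and the neighbour charged with 0.040 M ends at the same r as the flask, 0.162.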